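**Retrosynthetic overview**
- The 14-membered carbocycle and the oxirane are closed together in one operation: an intramolecular sulfur-ylide (Corey–Chaykovsky) epoxidation of a methyl ketone, with the ylide generated from a phenyl thioether and benzyne.
- The open-chain keto thioether gets its C3 carbinol from an enantioselective acetone aldol on an (E)-enal.
- The (E)-enal comes from a methyl ketone via a terminal alkyne and Zr-catalysed methylalumination; the (Z)-trisubstituted alkene comes from a Z-iodo-olefination followed by B-alkyl Suzuki coupling.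
- Both carbonyl termini and the C8 stereocentre come from ozonolysis of silyl-protected (R)-α-terpineol.
- Ring order: no ring before the final cyclisation; carbocycle and oxirane form in the same step; silyl groups are then exchanged for acetates.

Locants used below are those of the target as a 15-oxabicyclo[12.1.0]pentadecane: C1 = methyl-bearing oxirane carbon, C3 = carbinol, C8 = carbon bearing the side chain, C14 = oxirane CH.
Assumption: (R)-(+)-α-terpineol is bought in high ee (otherwise one step from (R)-limonene by oxymercuration–reduction).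
Assumption: the (R)-ligand titanium catalyst of step 8 adds to the Re face of enal 19; this is checked by Mosher analysis on the first batch and the (S)-ligand is used if the sense is opposite.

**Step 1**
Reactants: 1 (R)-(+)-α-terpineol
Product: 2 triethyl{[2-((R)-4-methylcyclohex-3-en-1-yl)propan-2-yl]oxy}silane
Conditions: TESOTf, 2,6-lutidine, CH2Cl2, 0 °C
Reagents that add atoms: triethylsilyl triflate, CC[Si](CC)(CC)OS(=O)(=O)C(F)(F)F
Why: Silylation of the hindered tertiary alcohol with the silyl triflate is reliable and prevents lactol formation after ring cleavage; the (R) centre (future C8) comes from the chiral pool and is not touched.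

**Step 2**
Reactants: 2 triethyl{[2-((R)-4-methylcyclohex-3-en-1-yl)propan-2-yl]oxy}silane
Product: 4 (R)-6-oxo-3-[2-(triethylsilyloxy)propan-2-yl]heptanal, via ozonide 3 (not isolated)
Conditions: O3, CH2Cl2, −78 °C; Me2S, −78 → 23 °C
Reagents that add atoms: ozone, [O-][O+]=O
Why: Ozonolysis with reductive work-up cleaves the only alkene to the keto aldehyde; the stereocentre is β to the aldehyde and γ to the ketone, so it cannot epimerise.

**Step 3**
Reactants: 4 (R)-6-oxo-3-[2-(triethylsilyloxy)propan-2-yl]heptanal; 5 ethyltriphenylphosphonium iodide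
Product: 9 (5R,7Z)-8-iodo-5-[2-(triethylsilyloxy)propan-2-yl]non-7-en-2-one, via ethylidenetriphenylphosphorane 6 (not isolated), via (1-iodoethyl)triphenylphosphonium iodide 7 (not isolated), via (1-iodoethylidene)triphenylphosphorane 8 (not isolated)
Conditions: 5, n-BuLi, THF, 23 °C; I2, −78 °C; NaN(SiMe3)2, −20 °C; then 4, −78 → −20 °C
Reagents that add atoms: iodine, II
Why: Wittig iodo-olefination with the α-iodo ylide is kinetically Z-selective (iodine cis to the chain) and at −78 °C the ylide takes the aldehyde and leaves the methyl ketone.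

**Step 4**
Reactants: 9 (5R,7Z)-8-iodo-5-[2-(triethylsilyloxy)propan-2-yl]non-7-en-2-one; 10 allyl phenyl sulfide
Product: 12 (5R,7Z)-8-methyl-11-(phenylsulfanyl)-5-[2-(triethylsilyloxy)propan-2-yl]undec-7-en-2-one, via B-[3-(phenylsulfanyl)propyl]-9-BBN 11 (not isolated)
Conditions: 10, 9-BBN (0.95 equiv relative to 10), THF, 23 °C; then 9, PdCl2(dppf) (10 mol%), AsPh3, Cs2CO3, DMF/H2O, 23 °C
Reagents that add atoms: none
Why: Anti-Markovnikov hydroboration followed by B-alkyl Suzuki–Miyaura coupling replaces iodine with retention of alkene geometry, giving the (Z)-trisubstituted alkene and installing the thioether that later becomes the ylide; no B–H is left to reduce the ketone.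

**Step 5**
Reactants: 12 (5R,7Z)-8-methyl-11-(phenylsulfanyl)-5-[2-(triethylsilyloxy)propan-2-yl]undec-7-en-2-one
Product: 15 triethyl({2-[(5R,7Z)-8-methyl-11-(phenylsulfanyl)undec-7-en-1-yn-5-yl]propan-2-yl}oxy)silane, via enol phosphate 13 (not isolated), via lithium acetylide 14 (not isolated)
Conditions: LiN(iPr)2 (1.05 equiv), THF, −78 °C; ClP(O)(OEt)2, −78 → 23 °C; LiN(iPr)2 (2.3 equiv), −78 → 23 °C; H2O
Reagents that add atoms: none
Why: Negishi's methyl ketone to terminal alkyne conversion: kinetic deprotonation on the methyl side, O-phosphorylation and base-induced elimination; silyl ether, thioether and the Z-alkene are inert to the amide base.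

**Step 6**
Reactants: 15 triethyl({2-[(5R,7Z)-8-methyl-11-(phenylsulfanyl)undec-7-en-1-yn-5-yl]propan-2-yl}oxy)silane
Product: 18 (2E,6R,8Z)-3,9-dimethyl-12-(phenylsulfanyl)-6-[2-(triethylsilyloxy)propan-2-yl]dodeca-2,8-dien-1-ol, via alkenyldimethylalane 16 (not isolated), via lithium alkenylalanate 17 (not isolated)
Conditions: Me3Al (2.5 equiv), Cp2ZrCl2 (0.25 equiv), ClCH2CH2Cl, 23 °C; n-BuLi, THF, −78 °C; (CH2O)n, −78 → 23 °C; aq. KNaC4H4O6
Reagents that add atoms: trimethylaluminium, C[Al](C)C; paraformaldehyde (as formaldehyde), C=O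
Why: Negishi Zr-catalysed carboalumination adds Me–Al syn with aluminium at the terminus, and hydroxymethylation of the ate complex proceeds with retention, so the trisubstituted alkene is formed E (≥98%).

**Step 7**
Reactants: 18 (2E,6R,8Z)-3,9-dimethyl-12-(phenylsulfanyl)-6-[2-(triethylsilyloxy)propan-2-yl]dodeca-2,8-dien-1-ol
Product: 19 (2E,6R,8Z)-3,9-dimethyl-12-(phenylsulfanyl)-6-[2-(triethylsilyloxy)propan-2-yl]dodeca-2,8-dienal
Conditions: MnO2 (20 equiv), CH2Cl2, 23 °C
Reagents that add atoms: none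
Why: MnO2 allylic oxidation is chemoselective for the allylic alcohol and leaves the thioether, the silyl ether and the E geometry untouched.

**Step 8**
Reactants: 19 (2E,6R,8Z)-3,9-dimethyl-12-(phenylsulfanyl)-6-[2-(triethylsilyloxy)propan-2-yl]dodeca-2,8-dienal; 20 2-methoxypropene
Product: 22 (4R,5E,9R,11Z)-4-hydroxy-6,12-dimethyl-15-(phenylsulfanyl)-9-[2-(triethylsilyloxy)propan-2-yl]pentadeca-5,11-dien-2-one, via methyl enol ether adduct 21 (not isolated)
Conditions: 20 (solvent), Ti(OiPr)4 (5 mol%), (R)-2-(3-bromo-5-tert-butylsalicylideneamino)-2'-hydroxy-1,1'-binaphthyl (5 mol%), 3,5-di-tert-butylsalicylic acid (5 mol%), 2,6-di-tert-butyl-4-methylpyridine, 0 °C; then PPTS, THF/H2O, 0 °C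
Reagents that add atoms: water, O
Why: Catalytic enantioselective acetone aldol (ene-type addition of 2-methoxypropene under a chiral titanium Lewis acid): Re-face attack sets C3 as R under catalyst control, and the very mild enol ether hydrolysis avoids ionising or dehydrating the allylic β-hydroxy ketone.

**Step 9**
Reactants: 22 (4R,5E,9R,11Z)-4-hydroxy-6,12-dimethyl-15-(phenylsulfanyl)-9-[2-(triethylsilyloxy)propan-2-yl]pentadeca-5,11-dien-2-one
Product: 23 (4R,5E,9R,11Z)-4-(tert-butyldimethylsilyloxy)-6,12-dimethyl-15-(phenylsulfanyl)-9-[2-(triethylsilyloxy)propan-2-yl]pentadeca-5,11-dien-2-one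
Conditions: TBSOTf, 2,6-lutidine, CH2Cl2, −78 °C
Reagents that add atoms: tert-butyldimethylsilyl triflate, CC(C)(C)[Si](C)(C)OS(=O)(=O)C(F)(F)F
Why: O-silylation at −78 °C with the weak base is faster than ketone enolisation, and the silyl ether (unlike an ester or free OH) resists β-elimination and retro-aldol in the next step; no stereocentre is touched.

**Step 10**
Reactants: 23 (4R,5E,9R,11Z)-4-(tert-butyldimethylsilyloxy)-6,12-dimethyl-15-(phenylsulfanyl)-9-[2-(triethylsilyloxy)propan-2-yl]pentadeca-5,11-dien-2-one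
Product: 25 (1R,3R,4E,8R,10Z,14R)-3-(tert-butyldimethylsilyloxy)-1,5,11-trimethyl-8-[2-(triethylsilyloxy)propan-2-yl]-15-oxabicyclo[12.1.0]pentadeca-4,10-diene, via diphenylsulfonium ylide 24 (not isolated)
Conditions: 2-(trimethylsilyl)phenyl triflate (3 equiv, syringe pump, 10 h), KF, 18-crown-6, THF, 0.002 M in 23, 0 → 23 °C
Reagents that add atoms: none
Why: Proposed new method: the thioether sulfur adds to benzyne, the aryl anion of the zwitterion removes the only available α-proton (C14–H, five-membered transition state) to give the non-stabilised diphenylsulfonium ylide 24 at a very low stationary concentration, and 24 attacks the C1 methyl ketone (irreversible betaine formation, then backside displacement of Ph2S), so carbocycle and oxirane close in one intramolecular Corey–Chaykovsky event; the closest known reactions are aryne-induced sulfonium ylide formation from thioethers and intermolecular epoxidation of methyl ketones by alkylidene diphenylsulfuranes; C1 and C14 are set here under substrate control, the anti betaine giving the trans-oxirane and attack anti to the C3 silyloxy group (1,3-anti, dipole-minimised conformer) giving 1R,14R, with modest selectivity expected and the other diastereomers removed by chromatography.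

**Step 11**
Reactants: 25 (1R,3R,4E,8R,10Z,14R)-3-(tert-butyldimethylsilyloxy)-1,5,11-trimethyl-8-[2-(triethylsilyloxy)propan-2-yl]-15-oxabicyclo[12.1.0]pentadeca-4,10-diene
Product: 27 (1R,3R,4E,8R,10Z,14R)-8-(2-acetoxypropan-2-yl)-1,5,11-trimethyl-15-oxabicyclo[12.1.0]pentadeca-4,10-dien-3-yl acetate (CNP0282098.2), via diol 26 (not isolated)
Conditions: Bu4NF, THF, 0 → 40 °C; concentrate; Ac2O, Et3N, DMAP, CH2Cl2, 35 °C
Reagents that add atoms: acetic anhydride, CC(=O)OC(C)=O
Why: Fluoride desilylation followed by DMAP-catalysed (Steglich) acetylation esterifies both the secondary allylic and the tertiary alcohol under non-acidic conditions that leave the oxirane, both alkenes and all four stereocentres unchanged.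

**Compound list**
1 | (R)-(+)-α-terpineol | CC1=CC[C@H](C(C)(C)O)CC1 | starting material
2 | triethyl{[2-((R)-4-methylcyclohex-3-en-1-yl)propan-2-yl]oxy}silane | CC1=CC[C@H](C(C)(C)O[Si](CC)(CC)CC)CC1 | intermediate
3 | ozonide (1,2,4-trioxolane) of 2, mixture at the acetal carbons | CC12CC[C@@H](C(C)(C)O[Si](CC)(CC)CC)CC(OO1)O2 | intermediate (not isolated)
4 | (R)-6-oxo-3-[2-(triethylsilyloxy)propan-2-yl]heptanal | CC(=O)CC[C@@H](C(C)(C)O[Si](CC)(CC)CC)CC=O | intermediate
5 | ethyltriphenylphosphonium iodide | CC[P+](c1ccccc1)(c1ccccc1)c1ccccc1.[I-] | starting material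
6 | ethylidenetriphenylphosphorane | CC=P(c1ccccc1)(c1ccccc1)c1ccccc1 | intermediate (not isolated)
7 | (1-iodoethyl)triphenylphosphonium iodide | CC(I)[P+](c1ccccc1)(c1ccccc1)c1ccccc1.[I-] | intermediate (not isolated)
8 | (1-iodoethylidene)triphenylphosphorane | CC(I)=P(c1ccccc1)(c1ccccc1)c1ccccc1 | intermediate (not isolated)
9 | (5R,7Z)-8-iodo-5-[2-(triethylsilyloxy)propan-2-yl]non-7-en-2-one | CC(=O)CC[C@@H](C(C)(C)O[Si](CC)(CC)CC)C/C=C(/C)I | intermediate
10 | allyl phenyl sulfide | C=CCSc1ccccc1 | starting material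
11 | B-[3-(phenylsulfanyl)propyl]-9-borabicyclo[3.3.1]nonane | c1ccc(SCCCB2C3CCCC2CCC3)cc1 | intermediate (not isolated)
12 | (5R,7Z)-8-methyl-11-(phenylsulfanyl)-5-[2-(triethylsilyloxy)propan-2-yl]undec-7-en-2-one | CC(=O)CC[C@@H](C(C)(C)O[Si](CC)(CC)CC)C/C=C(/C)CCCSc1ccccc1 | intermediate
13 | diethyl enol phosphate of 12 (terminal C=C) | C=C(OP(=O)(OCC)OCC)CC[C@@H](C(C)(C)O[Si](CC)(CC)CC)C/C=C(/C)CCCSc1ccccc1 | intermediate (not isolated)
14 | lithium acetylide of 15 | [Li]C#CCC[C@@H](C(C)(C)O[Si](CC)(CC)CC)C/C=C(/C)CCCSc1ccccc1 | intermediate (not isolated)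
15 | triethyl({2-[(5R,7Z)-8-methyl-11-(phenylsulfanyl)undec-7-en-1-yn-5-yl]propan-2-yl}oxy)silane | C#CCC[C@@H](C(C)(C)O[Si](CC)(CC)CC)C/C=C(/C)CCCSc1ccccc1 | intermediate
16 | (E)-alkenyldimethylalane from 15 (Me and Al cis) | C[Al](C)/C=C(\C)CC[C@@H](C(C)(C)O[Si](CC)(CC)CC)C/C=C(/C)CCCSc1ccccc1 | intermediate (not isolated)
17 | lithium butyl(dimethyl)alkenylalanate from 16 | [Li+].CCCC[Al-](C)(C)/C=C(\C)CC[C@@H](C(C)(C)O[Si](CC)(CC)CC)C/C=C(/C)CCCSc1ccccc1 | intermediate (not isolated)
18 | (2E,6R,8Z)-3,9-dimethyl-12-(phenylsulfanyl)-6-[2-(triethylsilyloxy)propan-2-yl]dodeca-2,8-dien-1-ol | OC/C=C(\C)CC[C@@H](C(C)(C)O[Si](CC)(CC)CC)C/C=C(/C)CCCSc1ccccc1 | intermediate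
19 | (2E,6R,8Z)-3,9-dimethyl-12-(phenylsulfanyl)-6-[2-(triethylsilyloxy)propan-2-yl]dodeca-2,8-dienal | O=C/C=C(\C)CC[C@@H](C(C)(C)O[Si](CC)(CC)CC)C/C=C(/C)CCCSc1ccccc1 | intermediate
20 | 2-methoxypropene | COC(C)=C | starting material
21 | (4R)-hydroxy 2-methoxy-1-alkene adduct of 19 and 20 | C=C(OC)C[C@@H](O)/C=C(\C)CC[C@@H](C(C)(C)O[Si](CC)(CC)CC)C/C=C(/C)CCCSc1ccccc1 | intermediate (not isolated)
22 | (4R,5E,9R,11Z)-4-hydroxy-6,12-dimethyl-15-(phenylsulfanyl)-9-[2-(triethylsilyloxy)propan-2-yl]pentadeca-5,11-dien-2-one | CC(=O)C[C@@H](O)/C=C(\C)CC[C@@H](C(C)(C)O[Si](CC)(CC)CC)C/C=C(/C)CCCSc1ccccc1 | intermediate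
23 | (4R,5E,9R,11Z)-4-(tert-butyldimethylsilyloxy)-6,12-dimethyl-15-(phenylsulfanyl)-9-[2-(triethylsilyloxy)propan-2-yl]pentadeca-5,11-dien-2-one | CC(=O)C[C@@H](O[Si](C)(C)C(C)(C)C)/C=C(\C)CC[C@@H](C(C)(C)O[Si](CC)(CC)CC)C/C=C(/C)CCCSc1ccccc1 | intermediate
24 | diphenylsulfonium ylide of 23 (carbanion at the former SCH2 carbon) | CC(=O)C[C@@H](O[Si](C)(C)C(C)(C)C)/C=C(\C)CC[C@@H](C(C)(C)O[Si](CC)(CC)CC)C/C=C(/C)CC[CH-][S+](c1ccccc1)c1ccccc1 | intermediate (not isolated)
25 | (1R,3R,4E,8R,10Z,14R)-3-(tert-butyldimethylsilyloxy)-1,5,11-trimethyl-8-[2-(triethylsilyloxy)propan-2-yl]-15-oxabicyclo[12.1.0]pentadeca-4,10-diene | CC(C)(C)[Si](C)(C)O[C@H]1/C=C(\C)CC[C@@H](C(C)(C)O[Si](CC)(CC)CC)C/C=C(/C)CC[C@H]2O[C@]2(C)C1 | intermediate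
26 | (1R,3R,4E,8R,10Z,14R)-8-(2-hydroxypropan-2-yl)-1,5,11-trimethyl-15-oxabicyclo[12.1.0]pentadeca-4,10-dien-3-ol | O[C@H]1/C=C(\C)CC[C@@H](C(C)(C)O)C/C=C(/C)CC[C@H]2O[C@]2(C)C1 | intermediate (not isolated)
27 | (1R,3R,4E,8R,10Z,14R)-8-(2-acetoxypropan-2-yl)-1,5,11-trimethyl-15-oxabicyclo[12.1.0]pentadeca-4,10-dien-3-yl acetate | CC(=O)O[C@H]1/C=C(\C)CC[C@@H](C(C)(C)OC(C)=O)C/C=C(/C)CC[C@H]2O[C@]2(C)C1 | target

**Step count**
Total steps: 11. Longest linear sequence: 11 (from 1).

**Steps most likely to fail**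

Step 10. Risks: benzyne capture is slow at high dilution, the non-stabilised ylide may decay before it cyclises, and four oxirane diastereomers are possible. Fallback: starting from 23, S-phenylation with diphenyliodonium triflate and Cu(O2CPh)2 (5 mol%) in chlorobenzene at 90 °C gives the isolable [(4Z,7R,10E,12R)-12-(tert-butyldimethylsilyloxy)-4,10-dimethyl-14-oxo-7-[2-(triethylsilyloxy)propan-2-yl]pentadeca-4,10-dien-1-yl]diphenylsulfonium triflate F1. Slow addition of this salt to KN(SiMe3)2 in THF at −78 °C (final 0.001 M) generates ylide 24 by deprotonation at low temperature, without fluoride or aryne, and 24 closes to 25, where the route is rejoined.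

Step 8. Risks: the β,β-disubstituted enal is a hindered acceptor, the sense and level of induction are not secured, and the allylic β-hydroxy ketone dehydrates easily. Fallback: starting from 19, allylboration with (+)-Ipc2B(allyl) (Et2O, −78 °C, ethanolamine work-up; Re-face attack, a reagent of well-established sense) gives (4R,5E,9R,11Z)-6,12-dimethyl-15-(phenylsulfanyl)-9-[2-(triethylsilyloxy)propan-2-yl]pentadeca-1,5,11-trien-4-ol F2. Silylation (TBSOTf, 2,6-lutidine, −78 °C) gives its tert-butyldimethylsilyl ether F3. Tsuji–Wacker oxidation of the terminal alkene (PdCl2 30 mol% or more because the thioether binds palladium, CuCl, O2, DMF/H2O) then gives methyl ketone 23, where the route is rejoined, one step longer.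

Step 3. Risks: moderate yield and incomplete Z-selectivity of the iodo-olefination, and the iodoalkene is sensitive. Fallback: starting from 4, one Wittig reaction with a preassembled branched ylide replaces steps 3 and 4. Ylide 6 (from 5 and n-BuLi) is alkylated with 3-iodopropyl phenyl sulfide to give triphenyl[5-(phenylsulfanyl)pentan-2-yl]phosphonium iodide F4; NaN(SiMe3)2 converts it into triphenyl[5-(phenylsulfanyl)pentan-2-ylidene]phosphorane F5; addition of 4 at −78 °C gives 12 directly, where the route is rejoined. The Z isomer should predominate because the larger ylide substituent ends up cis to the aldehyde chain; the E isomer is removed on AgNO3-impregnated silica.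

**Further compounds**
F1 | step 10 | [(4Z,7R,10E,12R)-12-(tert-butyldimethylsilyloxy)-4,10-dimethyl-14-oxo-7-[2-(triethylsilyloxy)propan-2-yl]pentadeca-4,10-dien-1-yl]diphenylsulfonium triflate | CC(=O)C[C@@H](O[Si](C)(C)C(C)(C)C)/C=C(\C)CC[C@@H](C(C)(C)O[Si](CC)(CC)CC)C/C=C(/C)CCC[S+](c1ccccc1)c1ccccc1.[O-]S(=O)(=O)C(F)(F)F
F2 | step 8 | (4R,5E,9R,11Z)-6,12-dimethyl-15-(phenylsulfanyl)-9-[2-(triethylsilyloxy)propan-2-yl]pentadeca-1,5,11-trien-4-ol | C=CC[C@@H](O)/C=C(\C)CC[C@@H](C(C)(C)O[Si](CC)(CC)CC)C/C=C(/C)CCCSc1ccccc1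
F3 | step 8 | tert-butyldimethylsilyl ether of F2 | C=CC[C@@H](O[Si](C)(C)C(C)(C)C)/C=C(\C)CC[C@@H](C(C)(C)O[Si](CC)(CC)CC)C/C=C(/C)CCCSc1ccccc1
F4 | step 3 | triphenyl[5-(phenylsulfanyl)pentan-2-yl]phosphonium iodide (racemic) | CC(CCCSc1ccccc1)[P+](c1ccccc1)(c1ccccc1)c1ccccc1.[I-]
F5 | step 3 | triphenyl[5-(phenylsulfanyl)pentan-2-ylidene]phosphorane | CC(CCCSc1ccccc1)=P(c1ccccc1)(c1ccccc1)c1ccccc1
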